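Ring B (C5–C10; ring A is C1–C5 plus C10) is cut at its C8–C9 ethano bridge, the one ring bond that carries no function and lies between two centres that can be set beforehand, C7 and quaternary C10. Ring A is made first: a bromonium-triggered semipinacol shift fixes C1–Br and C10 together. The key step is a tandem ring-closing metathesis/hydrogenation of a cyclohexene bearing a C10 hexenyl group and a C5–CH2–CH(CH2OH)–CH=CH2 arm. It closes ring B with C8–C9 saturated and spares the tetrasubstituted C4=C5 alkene, from which the C5 carbinol and the exocyclic methylene follow by epoxidation and isomerisation. The trienyl chain is grown last from the C7 hydroxymethyl group.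

Key step: step 8

Remark: ring atoms are labelled C1 (CHBr), C2, C3, C4 (bears C15), C5 (carbinol), C6, C7 (bears side-chain carbon C11), C8, C9, C10 (bears the methyl), and β is the face of the C10 methyl; in steps 1 and 5 the ligand enantiomer is assumed to be the one that delivers the drawn configuration.

Step 1
Reactants: 1 hex-1-yne; 2 2-methylcyclohex-2-en-1-one
Product: 5 (R)-1-[(E)-hex-1-en-1-yl]-2-methylcyclohex-2-en-1-ol, via (E)-hex-1-enylzirconocene chloride 3 (not isolated), via (E)-hex-1-enyl(methyl)zinc 4 (not isolated)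
Conditions: Cp2Zr(H)Cl, CH2Cl2, rt; Me2Zn, toluene, −78 °C; then 2, Ti(OiPr)4 (1.2 equiv), trans-cyclohexane-1,2-diamine bis(hydroxycamphorsulfonamide) ligand (10 mol%), toluene, rt
Reagents that add atoms: none
Why: Hydrozirconation of the alkyne and Zr-to-Zn transmetalation give an (E)-alkenylzinc that adds 1,2 to the enone under titanium bis(sulfonamide) catalysis (catalytic asymmetric alkenylation of a ketone), the chiral titanium complex telling the methyl-bearing sp2 flank from the CH2 flank of the carbonyl and so setting the tertiary carbinol centre (R).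

Step 2
Reactants: 5 (R)-1-[(E)-hex-1-en-1-yl]-2-methylcyclohex-2-en-1-ol
Product: 6 (2R,3R)-3-bromo-2-[(E)-hex-1-en-1-yl]-2-methylcyclohexan-1-one
Conditions: NBS, CH2Cl2, −40 °C to 0 °C
Reagents that add atoms: N-bromosuccinimide, BrN1C(=O)CCC1=O
Why: Halonium-induced semipinacol rearrangement: the more nucleophilic trisubstituted ring alkene takes up Br+ on the face of the hydroxyl and the antiperiplanar alkenyl group shifts from the carbinol carbon to C10 as the carbonyl forms, so that bromine at C1 and the migrated group end up trans and the single carbinol stereocentre is relayed into both C1 (R) and quaternary C10 (R).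

Step 3
Reactants: 6 (2R,3R)-3-bromo-2-[(E)-hex-1-en-1-yl]-2-methylcyclohexan-1-one
Product: 8 (2R,3R)-3-bromo-2-[(E)-hex-1-en-1-yl]-2,6-dimethylcyclohexan-1-one (both C6 epimers), via lithium enolate 7 (not isolated)
Conditions: LDA, THF, −78 °C; MeI, −78 °C to 0 °C
Reagents that add atoms: iodomethane, CI
Why: Kinetic enolate alkylation at C4, the only enolisable position because C10 is quaternary, installs the future C15 carbon, the mixture of C4 epimers being of no consequence since this centre becomes sp2 in step 4.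

Step 4
Reactants: 8 (2R,3R)-3-bromo-2-[(E)-hex-1-en-1-yl]-2,6-dimethylcyclohexan-1-one
Product: 10 (5R,6R)-5-bromo-6-[(E)-hex-1-en-1-yl]-2,6-dimethylcyclohex-1-en-1-yl trifluoromethanesulfonate, via potassium enolate 9 (not isolated)
Conditions: KHMDS, THF, −78 °C; PhNTf2, −78 °C to 0 °C
Reagents that add atoms: N-phenylbis(trifluoromethanesulfonimide), FC(F)(F)S(=O)(=O)N(c1ccccc1)S(=O)(=O)C(F)(F)F
Why: Deprotonation of the remaining C4–H and O-sulfonylation of the enolate (enol triflate formation) fixes the tetrasubstituted C4=C5 double bond in the only possible position and activates C5 for cross-coupling.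

Step 5
Reactants: 11 (E)-1,4-dibromobut-2-ene; 12 (chloromethyl)(isopropoxy)dimethylsilane
Product: 14 (S)-[2-(bromomethyl)but-3-en-1-yl](isopropoxy)dimethylsilane, via [(isopropoxydimethylsilyl)methyl]magnesium chloride 13 (not isolated)
Conditions: 12, Mg, Et2O, reflux; then 11, CuBr·SMe2 (3 mol%), (R,S,S)-binaphthol bis(1-phenylethyl)amine phosphoramidite (3.3 mol%), CH2Cl2, −78 °C
Reagents that add atoms: none
Why: Copper-catalysed asymmetric allylic alkylation (SN2′) of the symmetrical dibromide by the silylmethyl Grignard reagent should give the branched product, the chiral phosphoramidite–copper complex selecting the face of the allyl unit and so setting the future C7 centre (S), while the bromide left behind is no longer allylic and stays untouched.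

Step 6
Reactants: 14 (S)-[2-(bromomethyl)but-3-en-1-yl](isopropoxy)dimethylsilane; 10 (5R,6R)-5-bromo-6-[(E)-hex-1-en-1-yl]-2,6-dimethylcyclohex-1-en-1-yl trifluoromethanesulfonate
Product: 16 {(2S)-2-{[(5R,6R)-5-bromo-6-[(E)-hex-1-en-1-yl]-2,6-dimethylcyclohex-1-en-1-yl]methyl}but-3-en-1-yl}(isopropoxy)dimethylsilane, via alkylzinc bromide 15 (not isolated)
Conditions: 14, Zn dust, I2 (5 mol%), DMA, 70 °C; then 10, Pd(OAc)2 (5 mol%), SPhos (10 mol%), THF, 50 °C
Reagents that add atoms: none
Why: Negishi sp3–sp2 cross-coupling: zinc inserts into the primary C–Br bond and the resulting alkylzinc is coupled at C5, zerovalent palladium adding to the alkenyl C–OTf bond far faster than to the unactivated secondary C1–Br bond, so that the C5–C6 bond forms without touching C1, C7 or C10.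

Step 7
Reactants: 16 the coupled silane
Product: 17 (2S)-2-{[(5R,6R)-5-bromo-6-[(E)-hex-1-en-1-yl]-2,6-dimethylcyclohex-1-en-1-yl]methyl}but-3-en-1-ol
Conditions: H2O2 (30% aq), KF, KHCO3, THF/MeOH (1:1), rt
Reagents that add atoms: hydrogen peroxide, OO
Why: Tamao oxidation converts the C–Si(OiPr)Me2 bond into C–OH with retention under mild basic peroxide conditions that leave the alkenes and the secondary bromide untouched.

Step 8
Reactants: 17 (2S)-2-{[(5R,6R)-5-bromo-6-[(E)-hex-1-en-1-yl]-2,6-dimethylcyclohex-1-en-1-yl]methyl}but-3-en-1-ol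
Product: 19 [(2R,4aR,5R)-5-bromo-4a,8-dimethyl-1,2,3,4,4a,5,6,7-octahydronaphthalen-2-yl]methanol (1β-Br, 10β-CH3, 7β-CH2OH, C4=C5), via hexahydronaphthalene diene 18 (not isolated)
Conditions: second-generation Grubbs catalyst (5 mol%), ClCH2CH2Cl, 60 °C, argon sparge; then H2 (7 atm), 70 °C, same vessel
Reagents that add atoms: none
Why: The ruthenium alkylidene loads onto the terminal C8 vinyl group, undergoes [2+2] cycloaddition/cycloreversion with the C9 alkene on quaternary C10 and expels hex-1-ene, after which H2 turns the ruthenium residue into a hydride that saturates the new cis C8=C9 double bond. The closest known reaction type is ring-closing olefin metathesis run in tandem with hydrogenation by the same ruthenium charge. Ring B is closed as a six-membered carbocycle by olefin metathesis of a 1,7-diene, its two reacting alkenes being held together by the ring A template (C10, C5 and C6). No stereocentre is formed: C7 (from step 5) and C10 (from step 2) are carried through unchanged, and the ring junction is settled later because C5 is still sp2. The step needs chemoselectivity among three alkenes, which is secured by the tetrasubstituted, neopentyl-flanked C4=C5 bond being too hindered for both metathesis and hydrogenation. The secondary bromide and the free primary alcohol are tolerated by the ruthenium catalyst.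

Step 9
Reactants: 19 [(2R,4aR,5R)-5-bromo-4a,8-dimethyl-1,2,3,4,4a,5,6,7-octahydronaphthalen-2-yl]methanol
Product: 20 the 4α,5α-epoxide of 19 (epoxide oxygen on the face opposite the C10 methyl)
Conditions: mCPBA, CH2Cl2, −20 °C to 0 °C
Reagents that add atoms: 3-chloroperoxybenzoic acid, OOC(=O)c1cccc(Cl)c1
Why: Prilezhaev epoxidation of the only remaining alkene, the electron-rich tetrasubstituted C4=C5 bond, should take place on the α face opposite the axial C10 methyl group and thereby set the C5–O configuration.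

Step 10
Reactants: 20 the 4α,5α-epoxide
Product: 21 (1R,4aR,6R,8aR)-1-bromo-6-(hydroxymethyl)-8a-methyl-4-methylidenedecahydronaphthalen-4a-ol
Conditions: Et2Al(TMP) (4 equiv, from TMP, n-BuLi, Et2AlCl), toluene, 0 °C
Reagents that add atoms: none
Why: Aluminium amide-mediated epoxide-to-allylic alcohol isomerisation (syn β-elimination through a cyclic transition state): the bulky amide should remove the most accessible proton, that of the C4 methyl group on the oxygen face, so that the C4–O bond opens to the exocyclic methylene while the oxygen stays on C5 with retention (5α-OH).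

Step 11
Reactants: 21 (1R,4aR,6R,8aR)-1-bromo-6-(hydroxymethyl)-8a-methyl-4-methylidenedecahydronaphthalen-4a-ol
Product: 22 (2R,4aR,5R,8aR)-5-bromo-8a-hydroxy-4a-methyl-8-methylidenedecahydronaphthalene-2-carbaldehyde
Conditions: TEMPO (10 mol%), PhI(OAc)2, CH2Cl2, rt
Reagents that add atoms: none
Why: Oxoammonium (TEMPO)-catalysed oxidation with PhI(OAc)2 as terminal oxidant is selective for the primary alcohol, the tertiary allylic alcohol being inert, and the equatorial aldehyde trans to the 5α-hydroxyl cannot close to a lactol.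

Step 12
Reactants: 22 (2R,4aR,5R,8aR)-5-bromo-8a-hydroxy-4a-methyl-8-methylidenedecahydronaphthalene-2-carbaldehyde
Product: 23 (1R,4aR,6R,8aR)-1-bromo-6-ethynyl-8a-methyl-4-methylidenedecahydronaphthalen-4a-ol
Conditions: dimethyl (1-diazo-2-oxopropyl)phosphonate, K2CO3, MeOH, 0 °C to rt
Reagents that add atoms: dimethyl (1-diazo-2-oxopropyl)phosphonate, CC(=O)C(=[N+]=[N-])P(=O)(OC)OC
Why: Ohira–Bestmann (Seyferth–Gilbert) homologation turns the aldehyde into the terminal alkyne under mild carbonate conditions, and any base-induced epimerisation at C7 can only favour the required equatorial isomer.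

Step 13
Reactants: 24 2-methylbut-1-en-3-yne
Product: 26 (E)-1-iodo-3-methylbuta-1,3-diene, via dienylzirconocene chloride 25 (not isolated)
Conditions: Cp2Zr(H)Cl, THF, rt; then I2, 0 °C
Reagents that add atoms: iodine, II
Why: Hydrozirconation of the terminal alkyne of the enyne (syn, zirconium at the terminal carbon) followed by iodinolysis with retention should give the (E)-iododiene.

Step 14
Reactants: 23 (1R,4aR,6R,8aR)-1-bromo-6-ethynyl-8a-methyl-4-methylidenedecahydronaphthalen-4a-ol; 26 (E)-1-iodo-3-methylbuta-1,3-diene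
Product: 28 (1R,4aR,6R,8aR)-1-bromo-8a-methyl-4-methylidene-6-[(2E,4E)-6-methylhepta-2,4,6-trien-2-yl]decahydronaphthalen-4a-ol (CNP0385268.1), via alkenylalane 27 (not isolated)
Conditions: Me3Al (3 equiv), Cp2ZrCl2 (20 mol%), CH2Cl2, 0 °C to rt; then 26, Pd(PPh3)4 (5 mol%), THF, rt
Reagents that add atoms: trimethylaluminium, C[Al](C)C
Why: Negishi zirconium-catalysed carboalumination adds methyl and aluminium syn across the alkyne (aluminium terminal) to give the (E)-2-methylalkenylalane, which cross-couples with the (E)-iododiene under zerovalent palladium catalysis with retention at both partners, fixing both E double bonds while the hindered secondary bromide does not react.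

Compound list
1 | hex-1-yne | CCCCC#C | starting material
2 | 2-methylcyclohex-2-en-1-one | CC1=CCCCC1=O | starting material
3 | chlorobis(cyclopentadienyl)[(E)-hex-1-en-1-yl]zirconium | CCCC/C=C/[Zr](Cl)(C1C=CC=C1)C1C=CC=C1 | intermediate
4 | [(E)-hex-1-en-1-yl](methyl)zinc | CCCC/C=C/[Zn]C | intermediate
5 | (R)-1-[(E)-hex-1-en-1-yl]-2-methylcyclohex-2-en-1-ol | CCCC/C=C/[C@]1(O)CCCC=C1C | intermediate
6 | (2R,3R)-3-bromo-2-[(E)-hex-1-en-1-yl]-2-methylcyclohexan-1-one | CCCC/C=C/[C@@]1(C)[C@H](Br)CCCC1=O | intermediate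
7 | lithium enolate of 6 (C4=C5–OLi) | CCCC/C=C/[C@@]1(C)[C@H](Br)CCC=C1O[Li] | intermediate
8 | (2R,3R)-3-bromo-2-[(E)-hex-1-en-1-yl]-2,6-dimethylcyclohexan-1-one (both C6 epimers) | CCCC/C=C/[C@@]1(C)[C@H](Br)CCC(C)C1=O | intermediate
9 | potassium enolate of 8 | CCCC/C=C/[C@@]1(C)[C@H](Br)CCC(C)=C1O[K] | intermediate
10 | (5R,6R)-5-bromo-6-[(E)-hex-1-en-1-yl]-2,6-dimethylcyclohex-1-en-1-yl trifluoromethanesulfonate | CCCC/C=C/[C@@]1(C)[C@H](Br)CCC(C)=C1OS(=O)(=O)C(F)(F)F | intermediate
11 | (E)-1,4-dibromobut-2-ene | BrC/C=C/CBr | starting material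
12 | (chloromethyl)(isopropoxy)dimethylsilane | ClC[Si](C)(C)OC(C)C | starting material
13 | [(isopropoxydimethylsilyl)methyl]magnesium chloride | CC(C)O[Si](C)(C)C[Mg]Cl | intermediate
14 | (S)-[2-(bromomethyl)but-3-en-1-yl](isopropoxy)dimethylsilane | C=C[C@@H](C[Si](C)(C)OC(C)C)CBr | intermediate
15 | {(S)-2-[(isopropoxydimethylsilyl)methyl]but-3-en-1-yl}zinc bromide | C=C[C@@H](C[Si](C)(C)OC(C)C)C[Zn]Br | intermediate
16 | {(2S)-2-{[(5R,6R)-5-bromo-6-[(E)-hex-1-en-1-yl]-2,6-dimethylcyclohex-1-en-1-yl]methyl}but-3-en-1-yl}(isopropoxy)dimethylsilane | CCCC/C=C/[C@@]1(C)[C@H](Br)CCC(C)=C1C[C@H](C[Si](C)(C)OC(C)C)C=C | intermediate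
17 | (2S)-2-{[(5R,6R)-5-bromo-6-[(E)-hex-1-en-1-yl]-2,6-dimethylcyclohex-1-en-1-yl]methyl}but-3-en-1-ol | CCCC/C=C/[C@@]1(C)[C@H](Br)CCC(C)=C1C[C@H](CO)C=C | intermediate
18 | [(2S,4aR,5R)-5-bromo-4a,8-dimethyl-1,2,4a,5,6,7-hexahydronaphthalen-2-yl]methanol | OC[C@@H]1C=C[C@@]2(C)[C@H](Br)CCC(C)=C2C1 | intermediate
19 | [(2R,4aR,5R)-5-bromo-4a,8-dimethyl-1,2,3,4,4a,5,6,7-octahydronaphthalen-2-yl]methanol | OC[C@@H]1CC[C@@]2(C)[C@H](Br)CCC(C)=C2C1 | intermediate
20 | 4α,5α-epoxide of 19: (1β-bromo-4α,5α-epoxy-4,10β-dimethyldecalin-7β-yl)methanol | OC[C@@H]1CC[C@@]2(C)[C@H](Br)CC[C@@]3(C)O[C@@]23C1 | intermediate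
21 | (1R,4aR,6R,8aR)-1-bromo-6-(hydroxymethyl)-8a-methyl-4-methylidenedecahydronaphthalen-4a-ol | OC[C@@H]1CC[C@@]2(C)[C@H](Br)CCC(=C)[C@]2(O)C1 | intermediate
22 | (2R,4aR,5R,8aR)-5-bromo-8a-hydroxy-4a-methyl-8-methylidenedecahydronaphthalene-2-carbaldehyde | O=C[C@@H]1CC[C@@]2(C)[C@H](Br)CCC(=C)[C@]2(O)C1 | intermediate
23 | (1R,4aR,6R,8aR)-1-bromo-6-ethynyl-8a-methyl-4-methylidenedecahydronaphthalen-4a-ol | C#C[C@@H]1CC[C@@]2(C)[C@H](Br)CCC(=C)[C@]2(O)C1 | intermediate
24 | 2-methylbut-1-en-3-yne | C=C(C)C#C | starting material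
25 | chlorobis(cyclopentadienyl)[(E)-3-methylbuta-1,3-dien-1-yl]zirconium | C=C(C)/C=C/[Zr](Cl)(C1C=CC=C1)C1C=CC=C1 | intermediate
26 | (E)-1-iodo-3-methylbuta-1,3-diene | C=C(C)/C=C/I | intermediate
27 | (E)-2-methylalkenyl(dimethyl)alane of 23, with the C5 oxygen as its dimethylaluminium alkoxide | C[Al](C)/C=C(\C)[C@@H]1CC[C@@]2(C)[C@H](Br)CCC(=C)[C@]2(O[Al](C)C)C1 | intermediate
28 | (1R,4aR,6R,8aR)-1-bromo-8a-methyl-4-methylidene-6-[(2E,4E)-6-methylhepta-2,4,6-trien-2-yl]decahydronaphthalen-4a-ol | C=C(C)/C=C/C=C(\C)[C@@H]1CC[C@@]2(C)[C@H](Br)CCC(=C)[C@]2(O)C1 | target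

Total step count: 14 steps. Longest linear sequence: 12 steps (steps 1–4, 6–12 and 14; steps 5 and 13 are one-step side branches).

Steps most likely to fail

Step 2. The electrophilic bromine may be taken up by the hexenyl alkene, which would trigger a ring-enlarging shift of the ring carbon, or the bromonium ion may be captured by the hydroxyl group instead of triggering the alkenyl shift. The fallback removes the competing alkene before the shift and sets out from 5. Ethenolysis (ethene 1 atm, second-generation Hoveyda–Grubbs catalyst, CH2Cl2, 40 °C) should trim the hexenyl group to a vinyl group and give (R)-1-ethenyl-2-methylcyclohex-2-en-1-ol F1, whose monosubstituted alkene no longer competes for Br+. NBS should then give (2R,3R)-3-bromo-2-ethenyl-2-methylcyclohexan-1-one F2. This is carried through the chemistry of steps 3, 4, 6 and 7: its lithium enolate F3, the 2,6-dimethyl ketone F4, the potassium enolate F5, the enol triflate F6, the coupled silane F7 (from F6 and 15) and the alcohol F8. Ring closure of F8 under the conditions of step 8 expels ethene, passes through the same diene 18 and comes back to the route at 19.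

Step 6. Transmetalation and reductive elimination at the tetrasubstituted alkenylpalladium, which sits next to quaternary C10, may be so slow that reduction of the triflate or protonolysis of the alkylzinc takes over. The fallback brings in C6 as a one-carbon unit and makes the C6–C7 bond by auxiliary-controlled enolate alkylation, so that steps 5 and 7 are not needed; it sets out from 10. Stille coupling with (tributylstannyl)methanol (Pd(PPh3)4, LiCl, dioxane, 90 °C) should give {(5R,6R)-5-bromo-6-[(E)-hex-1-en-1-yl]-2,6-dimethylcyclohex-1-en-1-yl}methanol F9, and CBr4/PPh3 (CH2Cl2, 0 °C) the allylic bromide F10. (S)-4-Benzyl-3-[(E)-but-2-enoyl]oxazolidin-2-one is deprotonated with NaHMDS (THF, −78 °C) to its sodium dienolate F11, which is alkylated at the α-carbon by F10 on the face opposite the benzyl group (deconjugative Evans alkylation) to give the imide F12 with the required C7 configuration. LiBH4 (Et2O, MeOH, 0 °C) removes the auxiliary and the route is rejoined at 17.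

Step 10. The aluminium amide may abstract a proton from a ring methylene (C3 or C6) instead of the C4 methyl, or the Lewis acid may induce a 1,2-shift of the epoxide to a ketone. The fallback delivers the oxygen by an ene reaction instead of through an epoxide, so that step 9 is skipped; it sets out from 19. Dye-sensitised photo-oxygenation (O2, tetraphenylporphyrin, visible light, CH2Cl2, −20 °C; Schenck ene reaction, attack opposite the C10 methyl) should give [(2R,4aR,5R,8aR)-5-bromo-8a-hydroperoxy-4a-methyl-8-methylidenedecahydronaphthalen-2-yl]methanol F13, which is reduced in the same flask with PPh3 and comes back to the route at 21. Regioselectivity between the methyl and ring hydrogens is the weak point of this fallback.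

Further compounds
F1 | step 2 | (R)-1-ethenyl-2-methylcyclohex-2-en-1-ol | C=C[C@]1(O)CCCC=C1C
F2 | step 2 | (2R,3R)-3-bromo-2-ethenyl-2-methylcyclohexan-1-one | C=C[C@@]1(C)[C@H](Br)CCCC1=O
F3 | step 2 | lithium enolate of F2 | C=C[C@@]1(C)[C@H](Br)CCC=C1O[Li]
F4 | step 2 | (2R,3R)-3-bromo-2-ethenyl-2,6-dimethylcyclohexan-1-one (both C6 epimers) | C=C[C@@]1(C)[C@H](Br)CCC(C)C1=O
F5 | step 2 | potassium enolate of F4 | C=C[C@@]1(C)[C@H](Br)CCC(C)=C1O[K]
F6 | step 2 | (5R,6R)-5-bromo-6-ethenyl-2,6-dimethylcyclohex-1-en-1-yl trifluoromethanesulfonate | C=C[C@@]1(C)[C@H](Br)CCC(C)=C1OS(=O)(=O)C(F)(F)F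
F7 | step 2 | {(2S)-2-{[(5R,6R)-5-bromo-6-ethenyl-2,6-dimethylcyclohex-1-en-1-yl]methyl}but-3-en-1-yl}(isopropoxy)dimethylsilane | C=C[C@@]1(C)[C@H](Br)CCC(C)=C1C[C@H](C[Si](C)(C)OC(C)C)C=C
F8 | step 2 | (2S)-2-{[(5R,6R)-5-bromo-6-ethenyl-2,6-dimethylcyclohex-1-en-1-yl]methyl}but-3-en-1-ol | C=C[C@@]1(C)[C@H](Br)CCC(C)=C1C[C@H](CO)C=C
F9 | step 6 | {(5R,6R)-5-bromo-6-[(E)-hex-1-en-1-yl]-2,6-dimethylcyclohex-1-en-1-yl}methanol | CCCC/C=C/[C@@]1(C)[C@H](Br)CCC(C)=C1CO
F10 | step 6 | (3R,4R)-4-bromo-2-(bromomethyl)-3-[(E)-hex-1-en-1-yl]-1,3-dimethylcyclohex-1-ene | CCCC/C=C/[C@@]1(C)[C@H](Br)CCC(C)=C1CBr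
F11 | step 6 | sodium (Z)-dienolate of (S)-4-benzyl-3-[(E)-but-2-enoyl]oxazolidin-2-one | C=C/C=C(\O[Na])N1[C@@H](Cc2ccccc2)COC1=O
F12 | step 6 | (4S)-4-benzyl-3-[(2S)-2-{[(5R,6R)-5-bromo-6-[(E)-hex-1-en-1-yl]-2,6-dimethylcyclohex-1-en-1-yl]methyl}but-3-enoyl]oxazolidin-2-one | CCCC/C=C/[C@@]1(C)[C@H](Br)CCC(C)=C1C[C@@H](C=C)C(=O)N1[C@@H](Cc2ccccc2)COC1=O
F13 | step 10 | [(2R,4aR,5R,8aR)-5-bromo-8a-hydroperoxy-4a-methyl-8-methylidenedecahydronaphthalen-2-yl]methanol | OC[C@@H]1CC[C@@]2(C)[C@H](Br)CCC(=C)[C@]2(OO)C1
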